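**Plan**

- Ring numbering: C1 (C=O between C–OMe and C–chain), C2 (OMe), C3 (Me), C4 (C=O), C5 (OH), C6 (chain). In each ring the adjacent pair C5(OH)/C6(chain) corresponds to the two sp carbons of a 1-alkynylboronate, with boron standing in for the C5 oxygen.
- Retrosynthesis: C5–OH back to C5–B, quinone back to the para-methoxyphenol, then each ring is cut at C1–C6, C4–C5 and C3–C4 into an alkenyl(methoxy)carbene chromium complex (C1–C3), one CO (C4) and the alkynylboronate (C5, C6).
- Forward: the C18 diyne is built from the C14 diol and acetylide and borylated at both ends. Both benzene rings are then closed at once on the chain termini, and two oxidations finish the quinones.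
- Stereochemistry: the target has no stereocentre. Only the Z geometry of the enol ether in the carbene is carried, set by the allyl ether isomerization, and it vanishes on aromatization.

Key step: step 6

Remark: the linker is read as fourteen CH2 groups between the ring carbons; in the SMILES of 14 the η6 arene–chromium bonds are written as dots.

**Route**

Step 1
Reactants: 1 tetradecane-1,14-diol
Product: 2 1,14-dibromotetradecane
Conditions: CBr4, PPh3, CH2Cl2, 0 °C → rt
Reagents that add atoms: tetrabromomethane, BrC(Br)(Br)Br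
Why: Appel bromination, in which bromide displaces the alkoxyphosphonium leaving group by SN2 at each unhindered primary carbon.

Step 2
Reactants: 2 1,14-dibromotetradecane
Product: 3 octadeca-1,17-diyne
Conditions: LiC≡CH·H2NCH2CH2NH2 (3 equiv), DMSO, 10 °C → rt
Reagents that add atoms: lithium acetylide–ethylenediamine complex, [Li+].[C-]#C.NCCN
Why: SN2 alkylation of lithium acetylide by a primary bromide in DMSO is the standard terminal alkyne synthesis, and the unbranched primary centres disfavour elimination.

Step 3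
Reactants: 3 octadeca-1,17-diyne; 4 2-isopropoxy-4,4,5,5-tetramethyl-1,3,2-dioxaborolane
Product: 7 2,2'-(octadeca-1,17-diyne-1,18-diyl)bis(4,4,5,5-tetramethyl-1,3,2-dioxaborolane), via dilithium diacetylide 5 (not isolated), via dilithium bis(borate) complex 6 (not isolated)
Conditions: n-BuLi (2.1 equiv), THF, −78 °C; 4 (2.2 equiv), −78 °C; HCl in Et2O (2.2 equiv), −78 °C → rt
Reagents that add atoms: none
Why: Brown alkynylboronate synthesis, in which each lithium acetylide adds to the borate ester to give a stable ate complex, from which anhydrous HCl removes isopropoxide and leaves the pinacol alkynylboronate.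

Step 4
Reactants: 8 allyl methyl ether (3-methoxyprop-1-ene)
Product: 9 (Z)-1-methoxyprop-1-ene
Conditions: KOtBu (cat.), DMSO, rt; product distilled from the mixture
Reagents that add atoms: none
Why: Base-catalysed prototropic allyl-to-propenyl ether isomerization, which passes through the potassium-chelated cisoid oxyallyl anion and should therefore give mainly the Z enol ether.

Step 5
Reactants: 9 (Z)-1-methoxyprop-1-ene; 10 Cr(CO)6
Product: 13 pentacarbonyl[(2Z)-1,2-dimethoxybut-2-en-1-ylidene]chromium, via alkenyllithium 11 (not isolated), via lithium acyl chromate 12 (not isolated)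
Conditions: t-BuLi, THF/pentane, −78 → 0 °C; Cr(CO)6, Et2O, 0 °C → rt; solvent exchanged, MeOTf, CH2Cl2, 0 °C
Reagents that add atoms: methyl trifluoromethanesulfonate, COS(=O)(=O)C(F)(F)F
Why: Fischer carbene synthesis, in which the Z enol ether is lithiated at the oxygen-bearing vinylic carbon as dihydropyran is, the alkenyllithium adds to a CO ligand of Cr(CO)6, and MeOTf methylates the acyl chromate on oxygen with the alkene geometry retained.

Step 6
Reactants: 7 2,2'-(octadeca-1,17-diyne-1,18-diyl)bis(4,4,5,5-tetramethyl-1,3,2-dioxaborolane); 13 pentacarbonyl[(2Z)-1,2-dimethoxybut-2-en-1-ylidene]chromium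
Product: 15 1,14-bis[3-hydroxy-5,6-dimethoxy-4-methyl-2-(4,4,5,5-tetramethyl-1,3,2-dioxaborolan-2-yl)phenyl]tetradecane, via bis(tricarbonylchromium) arene complex 14 (not isolated)
Conditions: 13 (2.6 equiv), THF, 45 °C, Ar; then air, MeCN, rt
Reagents that add atoms: none
Why: Thermal loss of one CO from 13 lets each alkyne terminus of 7 insert into the Cr=C bond (C1–C6), CO then inserts to give a chromium-bound dienylketene (C4–C5), and closure onto the methyl-bearing alkene carbon (C3–C4) followed by enolization gives the phenol, first as its Cr(CO)3 complex 14 and, after exposure to air, as free 15. The closest known reactions are the Dötz benzannulation of alkenyl(methoxy)carbene chromium complexes with pinacol 1-alkynylboronates and that of cyclic alpha-alkoxyalkenyl (dihydropyranyl) carbene complexes with alkynes. Each of the two benzene rings closes by 6π electrocyclization of the dienylketene, a [3+2+1] assembly of three carbene-ligand carbons, two alkyne carbons and one CO. No stereocentre is formed, and the Z geometry of 13 merely places hydrogen, not methyl, on the inside of the closing triene. The step needs one orientation of alkyne insertion, boron-bearing carbon next to the CO-derived C4 and chain-bearing carbon next to the carbene carbon C1; the bulky pinacolboronate takes the position remote from the carbene carbon, as the larger alkyne substituent does in this reaction, while the primary CH2 sits beside it. The fourteen-carbon spacer keeps the two termini independent, and the excess of 13 is meant to drive both annulations to completion.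

Step 7
Reactants: 15 1,14-bis[3-hydroxy-5,6-dimethoxy-4-methyl-2-(4,4,5,5-tetramethyl-1,3,2-dioxaborolan-2-yl)phenyl]tetradecane
Product: 16 1,14-bis[5-methoxy-4-methyl-3,6-dioxo-2-(4,4,5,5-tetramethyl-1,3,2-dioxaborolan-2-yl)cyclohexa-1,4-dien-1-yl]tetradecane
Conditions: (NH4)2Ce(NO3)6 (5 equiv), MeCN/H2O, 0 °C
Reagents that add atoms: water, O
Why: Oxidative demethylation of a para-methoxyphenol, in which two-electron oxidation, water addition at the methoxy-bearing C1 and loss of methanol give the quinone, conditions under which quinone pinacolboronates are known to keep the C–B bond.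

Step 8
Reactants: 16 1,14-bis[5-methoxy-4-methyl-3,6-dioxo-2-(4,4,5,5-tetramethyl-1,3,2-dioxaborolan-2-yl)cyclohexa-1,4-dien-1-yl]tetradecane
Product: 18 1,14-bis(2-hydroxy-5-methoxy-4-methyl-3,6-dioxocyclohexa-1,4-dien-1-yl)tetradecane (CNP0278640.0), via bis(quinonyl borate) 17 (not isolated)
Conditions: Me3NO (3 equiv), CH2Cl2, 0 °C → rt; then aqueous NaH2PO4, dilute HCl work-up
Reagents that add atoms: trimethylamine N-oxide, C[N+](C)(C)[O-]
Why: Amine N-oxide oxidation of a carbon–boron bond, in which the N-oxide oxygen adds to boron, the quinonyl carbon migrates from boron to oxygen with loss of NMe3 and mild hydrolysis frees the hydroxyquinone, without a nucleophilic peroxide that could epoxidize the quinone.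

**Compound list**

1 | tetradecane-1,14-diol | OCCCCCCCCCCCCCCO | starting material
2 | 1,14-dibromotetradecane | BrCCCCCCCCCCCCCCBr | intermediate
3 | octadeca-1,17-diyne | C#CCCCCCCCCCCCCCCC#C | intermediate
4 | 2-isopropoxy-4,4,5,5-tetramethyl-1,3,2-dioxaborolane | CC(C)OB1OC(C)(C)C(C)(C)O1 | starting material
5 | 1,18-dilithiooctadeca-1,17-diyne (dilithium diacetylide) | [Li]C#CCCCCCCCCCCCCCCC#C[Li] | intermediate (not isolated)
6 | dilithium (octadeca-1,17-diyne-1,18-diyl)bis[isopropoxy(pinacolato)borate] | [Li+].[Li+].CC(C)O[B-]1(OC(C)(C)C(C)(C)O1)C#CCCCCCCCCCCCCCCC#C[B-]1(OC(C)C)OC(C)(C)C(C)(C)O1 | intermediate (not isolated)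
7 | 2,2'-(octadeca-1,17-diyne-1,18-diyl)bis(4,4,5,5-tetramethyl-1,3,2-dioxaborolane) | CC1(C)OB(OC1(C)C)C#CCCCCCCCCCCCCCCC#CB1OC(C)(C)C(C)(C)O1 | intermediate
8 | allyl methyl ether (3-methoxyprop-1-ene) | COCC=C | starting material
9 | (Z)-1-methoxyprop-1-ene | CO/C=C\C | intermediate
10 | chromium hexacarbonyl, Cr(CO)6 | O=C=[Cr](=C=O)(=C=O)(=C=O)(=C=O)=C=O | starting material
11 | (Z)-(1-methoxyprop-1-en-1-yl)lithium | CO/C([Li])=C\C | intermediate (not isolated)
12 | lithium pentacarbonyl[(2Z)-2-methoxybut-2-enoyl]chromate | [Li+].[O-]C(=[Cr](=C=O)(=C=O)(=C=O)(=C=O)=C=O)/C(OC)=C/C | intermediate (not isolated)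
13 | pentacarbonyl[(2Z)-1,2-dimethoxybut-2-en-1-ylidene]chromium, (CO)5Cr=C(OMe)–C(OMe)=CH–CH3 with methyl trans to the carbene carbon | COC(=[Cr](=C=O)(=C=O)(=C=O)(=C=O)=C=O)/C(OC)=C/C | intermediate
14 | bis(tricarbonylchromium) complex of 15, one Cr(CO)3 η6-bound to each new benzene ring | COc1c(OC)c(C)c(O)c(B2OC(C)(C)C(C)(C)O2)c1CCCCCCCCCCCCCCc1c(OC)c(OC)c(C)c(O)c1B1OC(C)(C)C(C)(C)O1.[Cr](=C=O)(=C=O)=C=O.[Cr](=C=O)(=C=O)=C=O | intermediate (not isolated)
15 | 1,14-bis[3-hydroxy-5,6-dimethoxy-4-methyl-2-(4,4,5,5-tetramethyl-1,3,2-dioxaborolan-2-yl)phenyl]tetradecane | COc1c(OC)c(C)c(O)c(B2OC(C)(C)C(C)(C)O2)c1CCCCCCCCCCCCCCc1c(OC)c(OC)c(C)c(O)c1B1OC(C)(C)C(C)(C)O1 | intermediate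
16 | 1,14-bis[5-methoxy-4-methyl-3,6-dioxo-2-(4,4,5,5-tetramethyl-1,3,2-dioxaborolan-2-yl)cyclohexa-1,4-dien-1-yl]tetradecane | COC1=C(C)C(=O)C(B2OC(C)(C)C(C)(C)O2)=C(CCCCCCCCCCCCCCC3=C(B4OC(C)(C)C(C)(C)O4)C(=O)C(C)=C(OC)C3=O)C1=O | intermediate
17 | 1,14-bis{5-methoxy-4-methyl-3,6-dioxo-2-[(4,4,5,5-tetramethyl-1,3,2-dioxaborolan-2-yl)oxy]cyclohexa-1,4-dien-1-yl}tetradecane | COC1=C(C)C(=O)C(OB2OC(C)(C)C(C)(C)O2)=C(CCCCCCCCCCCCCCC3=C(OB4OC(C)(C)C(C)(C)O4)C(=O)C(C)=C(OC)C3=O)C1=O | intermediate (not isolated)
18 | 1,14-bis(2-hydroxy-5-methoxy-4-methyl-3,6-dioxocyclohexa-1,4-dien-1-yl)tetradecane (CNP0278640.0) | COC1=C(C)C(=O)C(O)=C(CCCCCCCCCCCCCCC2=C(O)C(=O)C(C)=C(OC)C2=O)C1=O | target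

**Count and risks**

Total steps: 8. Longest linear sequence: 6 steps (1, 2, 3, 6, 7, 8); the carbene branch (steps 4 and 5) joins at step 6.

Steps most likely to fail:

1. Step 6. The two annulations may not both run to completion, and dienylketene intermediates carrying the electron-rich methoxyalkene may cyclize without CO insertion, so that mono- and bis-annulated boronates form together and resist separation. The fallback builds one ring per molecule and joins the halves afterwards; it sets out from 13 (with 4 for the borylation) and comes back at 15. Purchased 8-bromooct-1-ene (C=CCCCCCCBr) would be alkynylated with LiC≡CH·H2NCH2CH2NH2 in DMSO to dec-1-en-9-yne F1. This would be borylated as in step 3 (n-BuLi; 4; HCl in Et2O) to 2-(dec-9-en-1-yn-1-yl)-4,4,5,5-tetramethyl-1,3,2-dioxaborolane F2. A single benzannulation of F2 with 13 (THF, 45 °C; then air) should give 3,4-dimethoxy-2-methyl-5-(oct-7-en-1-yl)-6-(4,4,5,5-tetramethyl-1,3,2-dioxaborolan-2-yl)phenol F3. Homodimerizing olefin metathesis with the second-generation Grubbs catalyst, (H2IMes)(PCy3)Cl2Ru=CHPh, in CH2Cl2 at 40 °C would give 1,14-bis[3-hydroxy-5,6-dimethoxy-4-methyl-2-(4,4,5,5-tetramethyl-1,3,2-dioxaborolan-2-yl)phenyl]tetradec-7-ene F4 as a mixture of alkene isomers. Hydrogenation (H2, Pd/C, EtOAc) would then return to 15.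

2. Step 5. Deprotonation of 9 at the allylic methyl group, or incomplete vinylic lithiation while t-BuLi is consumed by THF, would leave little alkenyllithium for the acyl chromate; evaporative loss of the volatile enol ether adds to this. The fallback makes the acyl chromate from an acid chloride and the pentacarbonylchromate dianion; it sets out from 10 and comes back at 13. Purchased 2-oxobutanoic acid (CCC(=O)C(O)=O) would be converted with HC(OMe)3, MeOH and catalytic H2SO4 into methyl 2,2-dimethoxybutanoate F5. Acid-catalysed loss of methanol (catalytic TsOH, heat, distillation) should give methyl (Z)-2-methoxybut-2-enoate F6. Saponification with KOH in MeOH/H2O would give potassium (Z)-2-methoxybut-2-enoate F7, and (COCl)2 with catalytic DMF in CH2Cl2 would give (Z)-2-methoxybut-2-enoyl chloride F8. Reduction of 10 with C8K in THF would give dipotassium pentacarbonylchromate K2Cr(CO)5 F9, which should be acylated by F8 at −78 °C to potassium pentacarbonyl[(2Z)-2-methoxybut-2-enoyl]chromate F10. O-Methylation with MeOTf in CH2Cl2 then gives 13.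

3. Step 8. Migration of the electron-poor quinonyl carbon from boron to oxygen may be slow, so that protodeboronation or attack of the liberated amine on the methoxyquinone competes. The fallback inverts the order of the two oxidations; it sets out from 15 and comes back at 18. Oxidation of the aryl–boron bonds of 15 with NaBO3·4H2O in THF/H2O should give 3,3'-(tetradecane-1,14-diyl)bis(4,5-dimethoxy-6-methylbenzene-1,2-diol) F11. Treatment with (NH4)2Ce(NO3)6 in MeCN/H2O at 0 °C would then oxidize each para-methoxyphenol unit with loss of the C1 methyl group and give 18 directly.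

**Further compounds**

F1 | step 6 | dec-1-en-9-yne | C=CCCCCCCC#C
F2 | step 6 | 2-(dec-9-en-1-yn-1-yl)-4,4,5,5-tetramethyl-1,3,2-dioxaborolane | C=CCCCCCCC#CB1OC(C)(C)C(C)(C)O1
F3 | step 6 | 3,4-dimethoxy-2-methyl-5-(oct-7-en-1-yl)-6-(4,4,5,5-tetramethyl-1,3,2-dioxaborolan-2-yl)phenol | COc1c(OC)c(C)c(O)c(B2OC(C)(C)C(C)(C)O2)c1CCCCCCC=C
F4 | step 6 | 1,14-bis[3-hydroxy-5,6-dimethoxy-4-methyl-2-(4,4,5,5-tetramethyl-1,3,2-dioxaborolan-2-yl)phenyl]tetradec-7-ene (alkene geometry not defined) | COc1c(OC)c(C)c(O)c(B2OC(C)(C)C(C)(C)O2)c1CCCCCCC=CCCCCCCc1c(OC)c(OC)c(C)c(O)c1B1OC(C)(C)C(C)(C)O1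
F5 | step 5 | methyl 2,2-dimethoxybutanoate | CCC(OC)(OC)C(=O)OC
F6 | step 5 | methyl (Z)-2-methoxybut-2-enoate | C/C=C(\OC)C(=O)OC
F7 | step 5 | potassium (Z)-2-methoxybut-2-enoate | [K+].[O-]C(=O)/C(OC)=C/C
F8 | step 5 | (Z)-2-methoxybut-2-enoyl chloride | ClC(=O)/C(OC)=C/C
F9 | step 5 | dipotassium pentacarbonylchromate, K2Cr(CO)5 | [K+].[K+].[Cr-2](=C=O)(=C=O)(=C=O)(=C=O)=C=O
F10 | step 5 | potassium pentacarbonyl[(2Z)-2-methoxybut-2-enoyl]chromate | [K+].[O-]C(=[Cr](=C=O)(=C=O)(=C=O)(=C=O)=C=O)/C(OC)=C/C
F11 | step 8 | 3,3'-(tetradecane-1,14-diyl)bis(4,5-dimethoxy-6-methylbenzene-1,2-diol) | COc1c(OC)c(C)c(O)c(O)c1CCCCCCCCCCCCCCc1c(OC)c(OC)c(C)c(O)c1O
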